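The readings are simulated on assumed constants.

- In the blue run, 4.8 mol% of L had made Z worth 58.5 % of the Q by 4.00 h, so each L had turned over about 12.2 times.
- Two amounts seemed to me to matter: the turnovers asked of each L by the moment in question, and the turnovers an L lasts. Their ratio is the share of L already lost.

in all of them: Q 0.24 M

|  | J | L | remark |
|---|---|---|---|
| blue | 5 equiv | 4.8 mol% | run made earlier |
| amber | 5 equiv | 7.1 mol% | run made earlier |
| flask | 5.00 equiv | 9.5 mol% |  |

| run | time / h | Z / % | Q / % |
|---|---|---|---|
| blue | 0.417 | 26.7 | 51.2 |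
| blue | 1.33 | 45.6 | 21.4 |
| blue | 2.50 | 53.6 | 10.1 |
| blue | 4.00 | 58.5 | 4.2 |
| amber | 0.250 | 25.8 | 57.5 |
| amber | 0.667 | 45.6 | 30.4 |
| amber | 1.50 | 60.8 | 12.3 |
| amber | 4.00 | 69.9 | 1.7 |

(standard deviation of a reading: 0.5 percentage points)

- factor on the rate of making Z when 50 % of the Q are converted if L is charged twice over
- factor on the rate when 50 % of the Q are converted if L is charged at 2 mol% instead

- In the blue run, Z made per unit of mean Q fell from 0.878 h⁻¹ to 0.454 h⁻¹, while the mean count rose from 2.78 to 10.3 turnovers.
- I assumed that L is lost in step with its turnovers. A straight line through these two points then reaches zero at a reading of 18.4 turnovers, the life of an L, its turnover number (TON).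
- In the amber run's first reading, 60.7 % of the Q lost had become Z. I applied that share to the flask, so at 50 % conversion each L had turned over 3.20 times and 17.3 % of L was lost.
- Twice the L halves that loss if the share holds, so my factor was 2.21. With 2 mol%, less L than in the flask, each L works harder, so I put that factor under 0.211.
- The forecast gave 2.05 and 0.19, the first lower than mine: “I take values between these and keep the range wide.”

    Q + J + L → L + Z (k = 0.0216 M⁻² s⁻¹)
    Q + L → E (k = 0.00121 M⁻¹ s⁻¹)
    2 Q → D (k = 5.49 × 10⁻⁴ M⁻¹ s⁻¹)

- The flask gave 2.16 for twice the L and 0.162 for 2 mol%. At 50 % conversion with 2 mol%, 39.2 % of the catalyst stood as E. In the flask, the 76.4 % of Z at 6.00 h came to 8.04 turnovers per L charged, which against my reading of 18.4 turnovers reckons 43.7 % of L lost, and 40.7 % of the catalyst stood as E.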